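**Retrosynthetic overview**

1. Target 20 ⇐ bis-MOM ketone 19 ⇐ secondary aryl carbinol 18; the phenol MOM ethers come off last.
2. Prenyl at C2 ⇐ Wittig on a C2–CH2CHO arm ⇐ Claisen rearrangement of the C4–O vinyl ether 15, which also puts the ring alkene at C3=C4.
3. Allylic alcohol 14 ⇐ Wharton transposition of epoxy ketone 12 ⇐ enone 11, epoxidised trans to phenyl.
4. Key C–C bond C1–C(aryl): intermolecular aldol addition of the kinetic α'-enolate of enone 8 to aryl aldehyde 3 (made from 2,4,6-trihydroxybenzaldehyde).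
5. Enone 8 ⇐ cinnamaldehyde + tert-butyl 3-oxopentanoate by organocatalytic Michael addition (sets C6), aldol condensation and decarboxylation. The cyclohexene is the only ring built (step 3); the oxirane is transient (made in step 6, opened in step 7).

Convention: ring carbons C1–C6 in the Why lines follow the target numbering (C1 carries the aryl carbon, C2 the prenyl arm, C3 the methyl, C6 the phenyl). The carbinol carbon in 10–18 is carried as both epimers and is left undefined in the SMILES.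

Assumption: 8 is expected in about 90–95% ee, by analogy with the acetoacetate case, and is brought to >99% ee by recrystallisation of 12 or preparative chiral HPLC of 8.

**Route**

Step 1
Reactants: 1 2,4,6-trihydroxybenzaldehyde
Product: 2 2-hydroxy-4,6-bis(methoxymethoxy)benzaldehyde
Conditions: MOMCl (2.2 equiv), i-Pr2NEt, CH2Cl2, 0 °C to rt
Reagents that add atoms: chloromethyl methyl ether (MOMCl), COCCl
Why: Williamson-type O-alkylation (MOM protection) of the 4-OH and one ortho OH, while the second ortho OH stays free because it is hydrogen-bonded to the aldehyde.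

Step 2
Reactants: 2 2-hydroxy-4,6-bis(methoxymethoxy)benzaldehyde
Product: 3 2-methoxy-4,6-bis(methoxymethoxy)benzaldehyde
Conditions: MeI, K2CO3, acetone, reflux
Reagents that add atoms: iodomethane, CI
Why: Williamson ether synthesis on the remaining chelated phenol fixes the methyl ether that survives to the target.

Step 3
Reactants: 4 (E)-cinnamaldehyde; 5 tert-butyl 3-oxopentanoate
Product: 8 (5R)-2-methyl-5-phenylcyclohex-2-en-1-one, via Michael adduct 6 (not isolated), via cyclic keto ester 7 (not isolated)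
Conditions: (S)-2-{bis[3,5-bis(trifluoromethyl)phenyl](trimethylsilyloxy)methyl}pyrrolidine (10 mol%), toluene, rt; then p-TsOH·H2O (20 mol%), toluene, 80 °C
Reagents that add atoms: none
Why: Iminium-catalysed asymmetric Michael addition in which the bulky silyloxydiarylmethyl group of the (S)-catalyst blocks one face of the E-iminium ion, so the keto ester adds to the open face and sets C6 as R, after which acid drives the intramolecular aldol condensation through the ethyl-ketone enol and the tert-butyl ester is lost as isobutene and CO2.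

Step 4
Reactants: 8 (5R)-2-methyl-5-phenylcyclohex-2-en-1-one; 3 2-methoxy-4,6-bis(methoxymethoxy)benzaldehyde
Product: 10 (5R,6R)-6-{hydroxy[2-methoxy-4,6-bis(methoxymethoxy)phenyl]methyl}-2-methyl-5-phenylcyclohex-2-en-1-one, via lithium dienolate 9 (not isolated)
Conditions: LiN(i-Pr)2 (1.1 equiv), THF, −78 °C; then 3, −78 °C; sat. aq. NH4Cl at −78 °C
Reagents that add atoms: none
Why: Kinetic α'-deprotonation gives the cross-conjugated lithium dienolate, whose intermolecular aldol addition to the aldehyde occurs anti to the neighbouring phenyl group and so sets C1 trans to C6 (also the thermodynamic arrangement while C1 is still α to the ring ketone), the carbinol centre forming as an epimer mixture that is erased in step 12.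

Step 5
Reactants: 10 (5R,6R)-6-{hydroxy[2-methoxy-4,6-bis(methoxymethoxy)phenyl]methyl}-2-methyl-5-phenylcyclohex-2-en-1-one
Product: 11 (5R,6R)-6-{[tert-butyl(dimethyl)silyl]oxy[2-methoxy-4,6-bis(methoxymethoxy)phenyl]methyl}-2-methyl-5-phenylcyclohex-2-en-1-one
Conditions: TBSOTf, 2,6-lutidine, CH2Cl2, −78 to 0 °C
Reagents that add atoms: tert-butyldimethylsilyl trifluoromethanesulfonate (TBSOTf), CC(C)(C)[Si](C)(C)OS(=O)(=O)C(F)(F)F
Why: Silyl ether formation on the secondary alcohol blocks retro-aldol cleavage in the basic steps that follow and changes no stereocentre.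

Step 6
Reactants: 11 (5R,6R)-6-{[tert-butyl(dimethyl)silyl]oxy[2-methoxy-4,6-bis(methoxymethoxy)phenyl]methyl}-2-methyl-5-phenylcyclohex-2-en-1-one
Product: 12 (1R,3R,4R,6R)-3-{[tert-butyl(dimethyl)silyl]oxy[2-methoxy-4,6-bis(methoxymethoxy)phenyl]methyl}-1-methyl-4-phenyl-7-oxabicyclo[4.1.0]heptan-2-one
Conditions: 30% H2O2, NaOH (0.3 equiv), MeOH/THF, 0 °C
Reagents that add atoms: hydrogen peroxide, OO
Why: Weitz–Scheffer nucleophilic epoxidation in which hydroperoxide adds to C4 of the enone on the face opposite the C6 phenyl group, as with carvone, and the enolate closes the oxirane on that face, setting C3 and C4.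

Step 7
Reactants: 12 (1R,3R,4R,6R)-3-{[tert-butyl(dimethyl)silyl]oxy[2-methoxy-4,6-bis(methoxymethoxy)phenyl]methyl}-1-methyl-4-phenyl-7-oxabicyclo[4.1.0]heptan-2-one
Product: 14 (1R,4R,5R)-4-{[tert-butyl(dimethyl)silyl]oxy[2-methoxy-4,6-bis(methoxymethoxy)phenyl]methyl}-2-methyl-5-phenylcyclohex-2-en-1-ol, via epoxy hydrazone 13 (not isolated)
Conditions: N2H4·H2O (3 equiv), AcOH (0.2 equiv), MeOH, 0 °C to rt
Reagents that add atoms: none
Why: Wharton transposition in which the hydrazone opens the oxirane to an alkenyldiazene that loses N2, moving the alkene to C2=C3 while the C4–O bond and its configuration are untouched.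

Step 8
Reactants: 14 (1R,4R,5R)-4-{[tert-butyl(dimethyl)silyl]oxy[2-methoxy-4,6-bis(methoxymethoxy)phenyl]methyl}-2-methyl-5-phenylcyclohex-2-en-1-ol
Product: 15 tert-butyl({(1R,4R,6R)-4-(ethenyloxy)-3-methyl-6-phenylcyclohex-2-en-1-yl}[2-methoxy-4,6-bis(methoxymethoxy)phenyl]methoxy)dimethylsilane
Conditions: n-butyl vinyl ether (solvent), Pd(OCOCF3)2 (2 mol%), 4,7-diphenyl-1,10-phenanthroline (2 mol%), Et3N (10 mol%), 75 °C
Reagents that add atoms: butyl vinyl ether, C=COCCCC
Why: Palladium-catalysed transfer vinylation (transetherification) exchanges O–H for O–vinyl on the allylic alcohol without touching any stereocentre.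

Step 9
Reactants: 15 tert-butyl({(1R,4R,6R)-4-(ethenyloxy)-3-methyl-6-phenylcyclohex-2-en-1-yl}[2-methoxy-4,6-bis(methoxymethoxy)phenyl]methoxy)dimethylsilane
Product: 16 2-[(1S,5R,6R)-6-{[tert-butyl(dimethyl)silyl]oxy[2-methoxy-4,6-bis(methoxymethoxy)phenyl]methyl}-2-methyl-5-phenylcyclohex-2-en-1-yl]acetaldehyde
Conditions: toluene, 160 °C, sealed tube
Reagents that add atoms: none
Why: Claisen rearrangement whose [3,3] shift is suprafacial across the ring, so the CH2CHO carbon is delivered to C2 on the face that held the C4–O bond (trans to phenyl, cis to the C1 side chain) and the alkene returns to C3=C4.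

Step 10
Reactants: 16 2-[(1S,5R,6R)-6-{[tert-butyl(dimethyl)silyl]oxy[2-methoxy-4,6-bis(methoxymethoxy)phenyl]methyl}-2-methyl-5-phenylcyclohex-2-en-1-yl]acetaldehyde
Product: 17 tert-butyl({(1R,2S,6R)-3-methyl-2-(3-methylbut-2-en-1-yl)-6-phenylcyclohex-3-en-1-yl}[2-methoxy-4,6-bis(methoxymethoxy)phenyl]methoxy)dimethylsilane
Conditions: i-PrPPh3I, n-BuLi, THF, 0 °C; then 16, −78 °C to rt
Reagents that add atoms: isopropyltriphenylphosphonium iodide, CC(C)[P+](c1ccccc1)(c1ccccc1)c1ccccc1.[I-]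
Why: Wittig olefination with the non-stabilised isopropylidene ylide turns the aldehyde into the prenyl terminus, with no E/Z issue because the ylide carbon carries two methyl groups.

Step 11
Reactants: 17 tert-butyl({(1R,2S,6R)-3-methyl-2-(3-methylbut-2-en-1-yl)-6-phenylcyclohex-3-en-1-yl}[2-methoxy-4,6-bis(methoxymethoxy)phenyl]methoxy)dimethylsilane
Product: 18 {(1R,2S,6R)-3-methyl-2-(3-methylbut-2-en-1-yl)-6-phenylcyclohex-3-en-1-yl}[2-methoxy-4,6-bis(methoxymethoxy)phenyl]methanol
Conditions: Bu4NF, THF, rt to 45 °C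
Reagents that add atoms: none
Why: Fluoride-mediated desilylation frees the benzylic alcohol and leaves the MOM ethers and both alkenes untouched.

Step 12
Reactants: 18 {(1R,2S,6R)-3-methyl-2-(3-methylbut-2-en-1-yl)-6-phenylcyclohex-3-en-1-yl}[2-methoxy-4,6-bis(methoxymethoxy)phenyl]methanol
Product: 19 [2-methoxy-4,6-bis(methoxymethoxy)phenyl][(1R,2S,6R)-3-methyl-2-(3-methylbut-2-en-1-yl)-6-phenylcyclohex-3-en-1-yl]methanone
Conditions: Dess–Martin periodinane, CH2Cl2, 0 °C to rt
Reagents that add atoms: none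
Why: Dess–Martin oxidation under non-basic conditions converts both carbinol epimers into the one aryl ketone without epimerising C1.

Step 13
Reactants: 19 [2-methoxy-4,6-bis(methoxymethoxy)phenyl][(1R,2S,6R)-3-methyl-2-(3-methylbut-2-en-1-yl)-6-phenylcyclohex-3-en-1-yl]methanone
Product: 20 isopanduratin A, (2,4-dihydroxy-6-methoxyphenyl)[(1R,2S,6R)-3-methyl-2-(3-methylbut-2-en-1-yl)-6-phenylcyclohex-3-en-1-yl]methanone
Conditions: HCl (3 M aq., cat.), MeOH, 45 °C
Reagents that add atoms: none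
Why: Acid-catalysed transacetalisation cleaves both MOM ethers, while the isolated trisubstituted alkenes and the hindered, slowly enolising ketone α-centre C1 survive brief mild acid.

**Compound list**

1 | 2,4,6-trihydroxybenzaldehyde | O=Cc1c(O)cc(O)cc1O | starting material
2 | 2-hydroxy-4,6-bis(methoxymethoxy)benzaldehyde | O=Cc1c(O)cc(OCOC)cc1OCOC | intermediate
3 | 2-methoxy-4,6-bis(methoxymethoxy)benzaldehyde | O=Cc1c(OC)cc(OCOC)cc1OCOC | intermediate
4 | (E)-cinnamaldehyde | O=C/C=C/c1ccccc1 | starting material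
5 | tert-butyl 3-oxopentanoate | CCC(=O)CC(=O)OC(C)(C)C | starting material
6 | tert-butyl (3R)-5-oxo-3-phenyl-2-propanoylpentanoate (C2 epimers) | CCC(=O)C(C(=O)OC(C)(C)C)[C@H](c1ccccc1)CC=O | intermediate (not isolated)
7 | tert-butyl (6R)-3-methyl-2-oxo-6-phenylcyclohex-3-ene-1-carboxylate (C1 epimers) | O=C1C(C(=O)OC(C)(C)C)[C@H](c2ccccc2)CC=C1C | intermediate (not isolated)
8 | (5R)-2-methyl-5-phenylcyclohex-2-en-1-one | O=C1C[C@H](c2ccccc2)CC=C1C | intermediate
9 | lithium (3R)-6-methyl-3-phenylcyclohexa-1,5-dien-1-olate | [Li]OC1=C[C@H](c2ccccc2)CC=C1C | intermediate (not isolated)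
10 | (5R,6R)-6-{hydroxy[2-methoxy-4,6-bis(methoxymethoxy)phenyl]methyl}-2-methyl-5-phenylcyclohex-2-en-1-one; side chain trans to phenyl | O=C1[C@@H](C(O)c2c(OC)cc(OCOC)cc2OCOC)[C@H](c2ccccc2)CC=C1C | intermediate
11 | (5R,6R)-6-{[tert-butyl(dimethyl)silyl]oxy[2-methoxy-4,6-bis(methoxymethoxy)phenyl]methyl}-2-methyl-5-phenylcyclohex-2-en-1-one | O=C1[C@@H](C(O[Si](C)(C)C(C)(C)C)c2c(OC)cc(OCOC)cc2OCOC)[C@H](c2ccccc2)CC=C1C | intermediate
12 | (1R,3R,4R,6R)-3-{[tert-butyl(dimethyl)silyl]oxy[2-methoxy-4,6-bis(methoxymethoxy)phenyl]methyl}-1-methyl-4-phenyl-7-oxabicyclo[4.1.0]heptan-2-one; oxirane trans to phenyl | O=C1[C@@H](C(O[Si](C)(C)C(C)(C)C)c2c(OC)cc(OCOC)cc2OCOC)[C@H](c2ccccc2)C[C@H]2O[C@@]12C | intermediate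
13 | hydrazone of 12 at the ring ketone (ring stereocentres as in 12) | NN=C1[C@@H](C(O[Si](C)(C)C(C)(C)C)c2c(OC)cc(OCOC)cc2OCOC)[C@H](c2ccccc2)C[C@H]2O[C@@]12C | intermediate (not isolated)
14 | (1R,4R,5R)-4-{[tert-butyl(dimethyl)silyl]oxy[2-methoxy-4,6-bis(methoxymethoxy)phenyl]methyl}-2-methyl-5-phenylcyclohex-2-en-1-ol; OH trans to phenyl | O[C@@H]1C[C@@H](c2ccccc2)[C@H](C(O[Si](C)(C)C(C)(C)C)c2c(OC)cc(OCOC)cc2OCOC)C=C1C | intermediate
15 | tert-butyl({(1R,4R,6R)-4-(ethenyloxy)-3-methyl-6-phenylcyclohex-2-en-1-yl}[2-methoxy-4,6-bis(methoxymethoxy)phenyl]methoxy)dimethylsilane | C=CO[C@@H]1C[C@@H](c2ccccc2)[C@H](C(O[Si](C)(C)C(C)(C)C)c2c(OC)cc(OCOC)cc2OCOC)C=C1C | intermediate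
16 | 2-[(1S,5R,6R)-6-{[tert-butyl(dimethyl)silyl]oxy[2-methoxy-4,6-bis(methoxymethoxy)phenyl]methyl}-2-methyl-5-phenylcyclohex-2-en-1-yl]acetaldehyde | CC(C)(C)[Si](C)(C)OC(c1c(OC)cc(OCOC)cc1OCOC)[C@@H]1[C@H](CC=O)C(C)=CC[C@H]1c1ccccc1 | intermediate
17 | tert-butyl({(1R,2S,6R)-3-methyl-2-(3-methylbut-2-en-1-yl)-6-phenylcyclohex-3-en-1-yl}[2-methoxy-4,6-bis(methoxymethoxy)phenyl]methoxy)dimethylsilane | CC(C)(C)[Si](C)(C)OC(c1c(OC)cc(OCOC)cc1OCOC)[C@@H]1[C@H](CC=C(C)C)C(C)=CC[C@H]1c1ccccc1 | intermediate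
18 | {(1R,2S,6R)-3-methyl-2-(3-methylbut-2-en-1-yl)-6-phenylcyclohex-3-en-1-yl}[2-methoxy-4,6-bis(methoxymethoxy)phenyl]methanol | OC(c1c(OC)cc(OCOC)cc1OCOC)[C@@H]1[C@H](CC=C(C)C)C(C)=CC[C@H]1c1ccccc1 | intermediate
19 | [2-methoxy-4,6-bis(methoxymethoxy)phenyl][(1R,2S,6R)-3-methyl-2-(3-methylbut-2-en-1-yl)-6-phenylcyclohex-3-en-1-yl]methanone | COc1cc(OCOC)cc(OCOC)c1C(=O)[C@@H]1[C@H](CC=C(C)C)C(C)=CC[C@H]1c1ccccc1 | intermediate
20 | isopanduratin A, (2,4-dihydroxy-6-methoxyphenyl)[(1R,2S,6R)-3-methyl-2-(3-methylbut-2-en-1-yl)-6-phenylcyclohex-3-en-1-yl]methanone | COc1cc(O)cc(O)c1C(=O)[C@@H]1[C@H](CC=C(C)C)C(C)=CC[C@H]1c1ccccc1 | target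

**Totals and risks**

Total step count: 13. Longest linear sequence: 12 steps (1 → 2 → 3, then steps 4 to 13); the cinnamaldehyde branch is 11 steps.

Steps most likely to fail:

Step 4 (aldol of a hindered enolate with a hindered, electron-rich aldehyde; retro-aldol on work-up). The fallback sets out from 8. The kinetic enolate is trapped with Me3SiCl (LiN(i-Pr)2, THF, −78 °C) as trimethyl{[(3R)-6-methyl-3-phenylcyclohexa-1,5-dien-1-yl]oxy}silane F1. F1 then undergoes a Lewis-acid Mukaiyama aldol addition to 3 (BF3·OEt2, CH2Cl2, −78 °C), where the aldolate is silyl-capped and cannot revert. Aqueous work-up returns to the route at 10.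

Step 7 (Wharton transposition; hindered ketone, pyrazoline side products, modest yields). The fallback sets out from 12. NaBH4/CeCl3·7H2O in MeOH gives the epoxy alcohol 3-{[tert-butyl(dimethyl)silyl]oxy[2-methoxy-4,6-bis(methoxymethoxy)phenyl]methyl}-1-methyl-4-phenyl-7-oxabicyclo[4.1.0]heptan-2-ol F2. 1,1'-Thiocarbonyldiimidazole (toluene, 80 °C) converts it to the O-alkyl imidazole-1-carbothioate of that epoxy alcohol F3. Bu3SnH/AIBN (toluene, 80 °C) then generates the C2 radical, which opens the neighbouring oxirane; the oxygen radical is reduced and the allylic alcohol forms with the C4–O bond untouched. This returns to the route at 14.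

Step 9 (Claisen rearrangement delivering carbon cis to the bulky C1 side chain, after a vinylation of a hindered alcohol). The fallback sets out from 14 and bypasses 15. Eschenmoser–Claisen rearrangement with N,N-dimethylacetamide dimethyl acetal (xylene, 140 °C, neutral) gives 2-[(1S,5R,6R)-6-{[tert-butyl(dimethyl)silyl]oxy[2-methoxy-4,6-bis(methoxymethoxy)phenyl]methyl}-2-methyl-5-phenylcyclohex-2-en-1-yl]-N,N-dimethylacetamide F4 with the same suprafacial transfer. Partial reduction with LiAlH(OEt)3 (THF, 0 °C) returns to the route at 16.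

**Further compounds**

F1 | step 4 | trimethyl{[(3R)-6-methyl-3-phenylcyclohexa-1,5-dien-1-yl]oxy}silane | C[Si](C)(C)OC1=C[C@H](c2ccccc2)CC=C1C
F2 | step 7 | 3-{[tert-butyl(dimethyl)silyl]oxy[2-methoxy-4,6-bis(methoxymethoxy)phenyl]methyl}-1-methyl-4-phenyl-7-oxabicyclo[4.1.0]heptan-2-ol (C2 carbinol epimers; other stereocentres as in 12) | OC1[C@@H](C(O[Si](C)(C)C(C)(C)C)c2c(OC)cc(OCOC)cc2OCOC)[C@H](c2ccccc2)C[C@H]2O[C@@]12C
F3 | step 7 | O-alkyl 1H-imidazole-1-carbothioate of epoxy alcohol F2 (stereocentres as in F2) | S=C(OC1[C@@H](C(O[Si](C)(C)C(C)(C)C)c2c(OC)cc(OCOC)cc2OCOC)[C@H](c2ccccc2)C[C@H]2O[C@@]12C)n1ccnc1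
F4 | step 9 | 2-[(1S,5R,6R)-6-{[tert-butyl(dimethyl)silyl]oxy[2-methoxy-4,6-bis(methoxymethoxy)phenyl]methyl}-2-methyl-5-phenylcyclohex-2-en-1-yl]-N,N-dimethylacetamide | CC(C)(C)[Si](C)(C)OC(c1c(OC)cc(OCOC)cc1OCOC)[C@@H]1[C@H](CC(=O)N(C)C)C(C)=CC[C@H]1c1ccccc1
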